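**Retrosynthetic overview**

1. The target is ring A (2-acetylfilicinic acid unit) – CH2 – ring B (butanoylphloroglucinol) – CH2 – ring C (2-butanoylfilicinic acid unit). Both ring B–CH2 bonds are disconnected last, each made by Mannich base/enetrione (quinone-methide-type) C-alkylation of ring B, ring C first and ring A last.
2. Rings A and C both come from one filicinic acid by C-acylation (acetyl or butanoyl chloride); ring B is phloroglucinol, acylated once.
3. The filicinic acid ring is assembled in one operation from an acyclic β-ethoxyacryloyl chloride and ethoxyacetylene by a vinylketene [2+2] / 4π-opening / 6π-closure cascade. In ring A numbering (C1 = ring C=O between acetyl-bearing C2 and CH2-bearing C6; C3, C5 = C–OH; C4 = CMe2) this forms C1–C2 and C4–C5 together with C5–C6, while the old acyl–Cα bond (C5 to C2) is cleaved.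
4. Enabling feature: the quaternary gem-dimethyl carbon C4 of rings A and C. A Me2C= terminus can close onto a ketene carbon, and because C4 then bears no hydrogen the product stays a cyclohexa-2,4-dienone instead of tautomerising to a phenol. The oxygens at C1, C3 and C5 are the ynol ether, enol ether and ketene oxygens.
5. Ring order: the carbocycle of rings A and C (step 4) is the only ring built; ring B is bought as phloroglucinol.

Key step: step 4

Remark: filicinic acid (product of step 5) has a mirror plane through its CMe2 carbon and the opposite ring carbonyl carbon, so its two ring CH carbons are equivalent; the atom bookkeeping used here places the acetyl group on the CH that was the α-carbon of the acid chloride and the methylene bridge on the CH that came from ethoxyacetylene.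

**Route**

Step 1
Reactants: 1 ethyl 4-methyl-3-oxopentanoate
Product: 2 ethyl (2E)-3-ethoxy-4-methylpent-2-enoate
Conditions: HC(OEt)3 (1.5 equiv), H2SO4 (cat.), EtOH, rt to 60 °C; then distillation
Reagents that add atoms: triethyl orthoformate, CCOC(OCC)OCC
Why: Acid-catalysed ketalisation of the ketone by the orthoformate and loss of ethanol should give the conjugated β-ethoxyacrylate (standard enol ether formation from a β-keto ester), the E isomer being expected and both geometric isomers converging on the same ketene in step 4.

Step 2
Reactants: 2 ethyl (2E)-3-ethoxy-4-methylpent-2-enoate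
Product: 3 (2E)-3-ethoxy-4-methylpent-2-enoic acid
Conditions: KOH (1.5 equiv), EtOH/H2O, 60 °C; then 1 M HCl to pH 3 at 0 °C, rapid extraction
Reagents that add atoms: potassium hydroxide, [K+].[OH-]
Why: Ester saponification, in which the β-alkoxyacrylate (a vinylogous carbonate) should keep its enol ether through hydroxide treatment and a brief cold acidification.

Step 3
Reactants: 3 (2E)-3-ethoxy-4-methylpent-2-enoic acid
Product: 4 (2E)-3-ethoxy-4-methylpent-2-enoyl chloride
Conditions: (COCl)2 (1.2 equiv), DMF (cat.), CH2Cl2, 0 °C to rt; evaporate, use crude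
Reagents that add atoms: oxalyl chloride, O=C(Cl)C(=O)Cl
Why: Acid chloride formation through the Vilsmeier-type chloroiminium reagent, as used for β-alkoxyacryloyl chlorides, gives only volatile by-products.

Step 4
Reactants: 4 (2E)-3-ethoxy-4-methylpent-2-enoyl chloride; 5 ethoxyacetylene (ethoxyethyne)
Product: 9 3,5-diethoxy-6,6-dimethylcyclohexa-2,4-dien-1-one, via vinylketene 6 (not isolated), via cyclobutenone adduct 7 (not isolated), via dienylketene 8 (not isolated)
Conditions: 5 (3 equiv, about 40 wt% in hexanes), Et3N (1.3 equiv, slow addition), toluene, 0 °C to rt; then 100 °C, sealed tube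
Reagents that add atoms: none
Why: Et3N should effect 1,4-dehydrochlorination of 4 at the isopropyl methine to give (alkoxyvinyl)ketene 6, whose ketene C=C adds the ynol ether in a regioselective [2+2] cycloaddition (CH carbon of 5 to the ketene carbonyl carbon, forming ring A C5–C6; O-bearing carbon of 5 to the ketene α-carbon, forming ring A C1–C2) to give 4-alkenylcyclobutenone 7. On heating, 4π electrocyclic opening of 7 cleaves the old acyl–Cα bond to give dienylketene 8, and a 6π electrocyclization joins the ketene carbon to the Me2C= terminus (ring A C5–C4), creating the quaternary carbon. The closest known reaction type is the vinylketene–alkyne aromatic annulation (Danheiser benzannulation) with alkoxyalkynes, here arrested at the cyclohexa-2,4-dienone because the ring-closing terminus carries two methyl groups. Ring closures: the four-membered ring by [2+2] cycloaddition (reopened in the same operation) and the six-membered ring by thermal disrotatory 6π electrocyclization. No stereocentre is created in 9 (the one in transient 7 is racemic and is destroyed on ring opening). The step needs [2+2] rather than [4+2] chemoselectivity and head-to-tail regioselectivity, both secured by the polarity match between the electrophilic ketene carbon and the nucleophilic β-carbon of the ynol ether, while the (3E)-dienylketene needed for closure is funnelled through reversible cyclobutenone opening and excess 5 with slow base addition suppresses ketene dimerisation.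

Step 5
Reactants: 9 3,5-diethoxy-6,6-dimethylcyclohexa-2,4-dien-1-one
Product: 10 filicinic acid (3,5-dihydroxy-4,4-dimethylcyclohexa-2,5-dien-1-one)
Conditions: 2 M aq. HCl, THF, 50 °C
Reagents that add atoms: water, O
Why: Both ethoxy groups are vinylogous-ester enol ethers, so acid hydrolysis (conjugate addition of water, loss of ethanol) should give the symmetric, fully enolised cyclic β-triketone.

Step 6
Reactants: 10 filicinic acid
Product: 11 2-acetylfilicinic acid (2-acetyl-3,5-dihydroxy-4,4-dimethylcyclohexa-2,5-dien-1-one)
Conditions: AcCl (1.05 equiv), AlCl3 (3 equiv), PhNO2, rt to 50 °C; ice/aq. HCl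
Reagents that add atoms: acetyl chloride, CC(=O)Cl
Why: Friedel–Crafts-type C-acylation of the enolised β-triketone at one of its two equivalent nucleophilic CH carbons should stop at mono-acylation because the chelated 2-acyl product is deactivated.

Step 7
Reactants: 10 filicinic acid
Product: 12 2-butanoylfilicinic acid (2-butanoyl-3,5-dihydroxy-4,4-dimethylcyclohexa-2,5-dien-1-one)
Conditions: n-PrCOCl (1.05 equiv), AlCl3 (3 equiv), PhNO2, rt to 50 °C; ice/aq. HCl
Reagents that add atoms: butanoyl chloride, CCCC(=O)Cl
Why: The same Friedel–Crafts-type mono-C-acylation of the β-triketone, with butanoyl chloride.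

Step 8
Reactants: 13 phloroglucinol (benzene-1,3,5-triol)
Product: 14 1-(2,4,6-trihydroxyphenyl)butan-1-one
Conditions: n-PrCOCl (1.0 equiv), AlCl3 (3 equiv), PhNO2/CH2Cl2, 0 to 40 °C; ice/aq. HCl
Reagents that add atoms: butanoyl chloride, CCCC(=O)Cl
Why: Friedel–Crafts mono-acylation of phloroglucinol is self-limiting because the hydrogen-bonded aryl ketone deactivates the ring.

Step 9
Reactants: 12 2-butanoylfilicinic acid; 14 1-(2,4,6-trihydroxyphenyl)butan-1-one
Product: 17 2-butanoyl-6-[(3-butanoyl-2,4,6-trihydroxyphenyl)methyl]-3,5-dihydroxy-4,4-dimethylcyclohexa-2,5-dien-1-one, via Mannich base 15 (not isolated), via enetrione 16 (not isolated)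
Conditions: Me2N=CH2+ I− (1.05 equiv), MeCN, 0 °C to rt; then 14 (3 equiv), NaOAc (1.2 equiv), 1,4-dioxane, 70 °C
Reagents that add atoms: N,N-dimethylmethylideneammonium iodide (Eschenmoser's salt), C=[N+](C)C.[I-]
Why: Mannich aminomethylation of the single nucleophilic ring CH of 12 gives 15, which on acetate buffering should lose dimethylamine to enetrione 16 (a quinone-methide-type acceptor) that C-alkylates the phloroglucinol ring of 14 by conjugate addition, the excess of 14 keeping the alkylation at one of its two equivalent positions.

Step 10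
Reactants: 11 2-acetylfilicinic acid; 17 2-butanoyl-6-[(3-butanoyl-2,4,6-trihydroxyphenyl)methyl]-3,5-dihydroxy-4,4-dimethylcyclohexa-2,5-dien-1-one
Product: 20 2-acetyl-6-({3-butanoyl-5-[(5-butanoyl-2,4-dihydroxy-3,3-dimethyl-6-oxocyclohexa-1,4-dien-1-yl)methyl]-2,4,6-trihydroxyphenyl}methyl)-3,5-dihydroxy-4,4-dimethylcyclohexa-2,5-dien-1-one, via Mannich base 18 (not isolated), via enetrione 19 (not isolated)
Conditions: Me2N=CH2+ I− (1.05 equiv), MeCN, 0 °C to rt; then 17 (1.0 equiv), NaOAc (1.2 equiv), 1,4-dioxane, 60 °C
Reagents that add atoms: N,N-dimethylmethylideneammonium iodide (Eschenmoser's salt), C=[N+](C)C.[I-]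
Why: The same Mannich/elimination/conjugate-addition sequence is regiochemically unambiguous here because 11 has one nucleophilic CH and 17 one free aromatic CH, and the mild buffer and moderate temperature are chosen to avoid retro-Michael exchange of the bridge already present.

**Compound list**

1 | ethyl 4-methyl-3-oxopentanoate | CCOC(=O)CC(=O)C(C)C | starting material
2 | ethyl (2E)-3-ethoxy-4-methylpent-2-enoate | CCO/C(C(C)C)=C/C(=O)OCC | intermediate
3 | (2E)-3-ethoxy-4-methylpent-2-enoic acid | CCO/C(C(C)C)=C/C(=O)O | intermediate
4 | (2E)-3-ethoxy-4-methylpent-2-enoyl chloride | CCO/C(C(C)C)=C/C(=O)Cl | intermediate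
5 | ethoxyacetylene (ethoxyethyne) | C#COCC | starting material
6 | vinylketene: 3-ethoxy-4-methylpenta-1,3-dien-1-one | CCOC(C=C=O)=C(C)C | intermediate
7 | cyclobutenone adduct: (±)-3-ethoxy-4-(1-ethoxy-2-methylprop-1-en-1-yl)cyclobut-2-en-1-one | CCOC1=CC(=O)C1C(OCC)=C(C)C | intermediate
8 | dienylketene: (3E)-3,5-diethoxy-6-methylhepta-1,3,5-trien-1-one | O=C=C/C(OCC)=C\C(OCC)=C(C)C | intermediate
9 | 3,5-diethoxy-6,6-dimethylcyclohexa-2,4-dien-1-one | CCOC1=CC(=O)C(C)(C)C(OCC)=C1 | intermediate
10 | filicinic acid (3,5-dihydroxy-4,4-dimethylcyclohexa-2,5-dien-1-one) | CC1(C)C(O)=CC(=O)C=C1O | intermediate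
11 | 2-acetylfilicinic acid (2-acetyl-3,5-dihydroxy-4,4-dimethylcyclohexa-2,5-dien-1-one) | CC(=O)C1=C(O)C(C)(C)C(O)=CC1=O | intermediate
12 | 2-butanoylfilicinic acid (2-butanoyl-3,5-dihydroxy-4,4-dimethylcyclohexa-2,5-dien-1-one) | CCCC(=O)C1=C(O)C(C)(C)C(O)=CC1=O | intermediate
13 | phloroglucinol (benzene-1,3,5-triol) | Oc1cc(O)cc(O)c1 | starting material
14 | 1-(2,4,6-trihydroxyphenyl)butan-1-one | CCCC(=O)c1c(O)cc(O)cc1O | intermediate
15 | Mannich base of 12: 2-butanoyl-6-[(dimethylamino)methyl]-3,5-dihydroxy-4,4-dimethylcyclohexa-2,5-dien-1-one | CCCC(=O)C1=C(O)C(C)(C)C(O)=C(CN(C)C)C1=O | intermediate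
16 | enetrione from 15: 2-butanoyl-3-hydroxy-4,4-dimethyl-6-methylidenecyclohex-2-ene-1,5-dione | CCCC(=O)C1=C(O)C(C)(C)C(=O)C(=C)C1=O | intermediate
17 | ring B–ring C dimer: 2-butanoyl-6-[(3-butanoyl-2,4,6-trihydroxyphenyl)methyl]-3,5-dihydroxy-4,4-dimethylcyclohexa-2,5-dien-1-one | CCCC(=O)C1=C(O)C(C)(C)C(O)=C(Cc2c(O)cc(O)c(C(=O)CCC)c2O)C1=O | intermediate
18 | Mannich base of 11: 2-acetyl-6-[(dimethylamino)methyl]-3,5-dihydroxy-4,4-dimethylcyclohexa-2,5-dien-1-one | CC(=O)C1=C(O)C(C)(C)C(O)=C(CN(C)C)C1=O | intermediate
19 | enetrione from 18: 2-acetyl-3-hydroxy-4,4-dimethyl-6-methylidenecyclohex-2-ene-1,5-dione | CC(=O)C1=C(O)C(C)(C)C(=O)C(=C)C1=O | intermediate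
20 | target (no stereocentres): 2-acetyl-6-({3-butanoyl-5-[(5-butanoyl-2,4-dihydroxy-3,3-dimethyl-6-oxocyclohexa-1,4-dien-1-yl)methyl]-2,4,6-trihydroxyphenyl}methyl)-3,5-dihydroxy-4,4-dimethylcyclohexa-2,5-dien-1-one | CCCC(=O)C1=C(O)C(C)(C)C(O)=C(Cc2c(O)c(CC3=C(O)C(C)(C)C(O)=C(C(C)=O)C3=O)c(O)c(C(=O)CCC)c2O)C1=O | target

**Step count and risks**

Total step count: 10. Longest linear sequence: 8 steps (1, 2, 3, 4, 5, 7, 9, 10).

Steps most likely to fail:

Step 4. The 1,4-dehydrochlorination at the hindered isopropyl methine may be slow, and the vinylketene may be consumed by dimerisation or by amine-salt chemistry before the ynol ether intercepts it. Fallback, known chemistry: it sets out from 5 and commercial 2-methylpropanoyl chloride. Et3N in ether generates dimethylketene F1, which adds 5 in a [2+2] cycloaddition to give the distillable 3-ethoxy-4,4-dimethylcyclobut-2-en-1-one F2. Heated with a further equivalent of 5 (toluene, 100 °C, sealed tube), F2 should open thermally to the same vinylketene 6 without base or salts and run through 7 and 8, coming back to the route at 9.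

Step 10. Retro-Michael exchange of the bridge already present in 17 may scramble the filicinic units, and enetrione 19 may be captured by 11 released through retro-Mannich reaction, giving a symmetric bis-filicinic by-product. Fallback with reversed polarity: it sets out from 17. Aminomethylation with Eschenmoser's salt at the only free aromatic CH gives the isolable dimer Mannich base F3. Warmed with 11 and NaOAc (dioxane, 50 °C), F3 should lose dimethylamine to the ortho-quinone methide F4, which is trapped by the single nucleophilic CH of 11, coming back at 20. The electrophile then sits on the partner that has no second reactive site, and 11 cannot self-couple.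

Step 9. Alkylation of 14 may continue at its second free position, giving a statistical mixture of mono- and bis-adducts that is hard to separate. Fallback: it sets out from 14. Mono-aminomethylation with one equivalent of Eschenmoser's salt gives the zwitterionic Mannich base F5, purified by crystallisation so that the degree of substitution is fixed before coupling. Heating F5 with 12 and NaOAc should give, through ortho-quinone methide F6 and attack by the single nucleophilic CH of 12, the dimer, coming back at 17.

**Further compounds**

F1 | step 4 | dimethylketene (2-methylprop-1-en-1-one) | CC(C)=C=O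
F2 | step 4 | 3-ethoxy-4,4-dimethylcyclobut-2-en-1-one | CCOC1=CC(=O)C1(C)C
F3 | step 10 | dimer Mannich base: 2-butanoyl-6-({3-butanoyl-5-[(dimethylamino)methyl]-2,4,6-trihydroxyphenyl}methyl)-3,5-dihydroxy-4,4-dimethylcyclohexa-2,5-dien-1-one | CCCC(=O)C1=C(O)C(C)(C)C(O)=C(Cc2c(O)c(CN(C)C)c(O)c(C(=O)CCC)c2O)C1=O
F4 | step 10 | ortho-quinone methide from F3: 2-butanoyl-6-[(5-butanoyl-2,6-dihydroxy-3-methylidene-4-oxocyclohexa-1,5-dien-1-yl)methyl]-3,5-dihydroxy-4,4-dimethylcyclohexa-2,5-dien-1-one | CCCC(=O)C1=C(O)C(C)(C)C(O)=C(CC2=C(O)C(=C)C(=O)C(C(=O)CCC)=C2O)C1=O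
F5 | step 9 | 1-{3-[(dimethylamino)methyl]-2,4,6-trihydroxyphenyl}butan-1-one | CCCC(=O)c1c(O)cc(O)c(CN(C)C)c1O
F6 | step 9 | ortho-quinone methide from F5: 2-butanoyl-3,5-dihydroxy-6-methylidenecyclohexa-2,4-dien-1-one | CCCC(=O)C1=C(O)C=C(O)C(=C)C1=O
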